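The route rests on inserting an isobutyraldehyde unit (C6–C7; longipinane numbering, C1 = enone carbonyl, C5/C10 = one-carbon bridges of the bicyclo[3.1.1]heptane) between bridge carbon C5 and the methyl carbon C8 of a C10 acetyl group. The key step exploits the seven-membered ring C5–C6–C7–C8–C9–C10–C11: its 1,3-dioxygenation (C7–O, C9–O) is an aldol retron and C5 is a former cyclobutanone carbon. In one pot a selenium-stabilised cation at C5 captures the isobutyraldehyde silyl enol ether (C5–C6) and the released aldehyde condenses with the acetyl group (C7–C8). The precursor, a norpinanone selenoketal, comes from an intramolecular vinylketene–alkene [2+2] cycloaddition.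

Key step: step 9

Remark (numbering): tricyclic compounds carry longipinane numbering: C1 ketone, C2=C3, C4 and C11 bridgeheads, C5 and C10 one-carbon bridges, C6 CMe2, C7 senecioate carbon, C8 CH2, C9 tiglate carbon, C12 methyl on C3.
Remark (assumption): in the two catalyst-controlled steps (3 and 10) the catalyst enantiomer is chosen to give the configuration drawn; the sense of induction has to be confirmed on the first batch.
Remark (assumption): compounds 1, 3, 13, 20 and 22 are purchased.

Step 1
Reactants: 1 (E)-3-methylpent-2-en-4-yn-1-ol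
Product: 2 (E)-3-methylpent-2-en-4-ynal
Conditions: activated MnO2, CH2Cl2, rt
Reagents that add atoms: none
Why: Allylic alcohol oxidation with MnO2 should stop at the enal and leave the alkyne and the E-alkene untouched.

Step 2
Reactants: 3 methyl 3-methylbut-2-enoate
Product: 4 tert-butyl[(1-methoxy-3-methylbuta-1,3-dien-1-yl)oxy]dimethylsilane
Conditions: LDA, THF, −78 °C; TBSCl, DMPU, −78 °C → rt
Reagents that add atoms: tert-butyldimethylsilyl chloride, CC(C)(C)[Si](C)(C)Cl
Why: γ-Deprotonation of the senecioate and O-silylation of the dienolate (silyl dienol ether formation) should give the γ-nucleophile for the vinylogous aldol reaction.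

Step 3
Reactants: 2 (E)-3-methylpent-2-en-4-ynal; 4 tert-butyl[(1-methoxy-3-methylbuta-1,3-dien-1-yl)oxy]dimethylsilane
Product: 5 methyl (2E,5S,6E)-5-hydroxy-3,7-dimethylnona-2,6-dien-8-ynoate
Conditions: SiCl4, chiral bisphosphoramide (5 mol%), CH2Cl2, −78 °C; aq. NaHCO3
Reagents that add atoms: none
Why: Catalytic enantioselective vinylogous Mukaiyama aldol reaction: the dienol ether should react only through its γ-carbon in an open transition state while the chiral Lewis-base-bound trichlorosilyl cation selects the aldehyde face, which sets C5 as S.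

Step 4
Reactants: 5 methyl (2E,5S,6E)-5-hydroxy-3,7-dimethylnona-2,6-dien-8-ynoate
Product: 6 methyl (2E,5S,6E)-5-(tert-butyldimethylsilyloxy)-3,7-dimethylnona-2,6-dien-8-ynoate
Conditions: TBSOTf, 2,6-lutidine, CH2Cl2, −78 °C
Reagents that add atoms: tert-butyldimethylsilyl triflate, CC(C)(C)[Si](C)(C)OS(=O)(=O)C(F)(F)F
Why: Standard silylation should mask the secondary alcohol for the acid chloride and ketene chemistry without touching the stereocentre.

Step 5
Reactants: 6 methyl (2E,5S,6E)-5-(tert-butyldimethylsilyloxy)-3,7-dimethylnona-2,6-dien-8-ynoate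
Product: 7 (2E,5S,6E)-5-(tert-butyldimethylsilyloxy)-3,7-dimethylnona-2,6-dien-8-ynoic acid
Conditions: LiOH·H2O, THF/MeOH/H2O, rt; dilute HCl
Reagents that add atoms: lithium hydroxide, [Li+].[OH-]
Why: Saponification of the methyl ester; the β,β-disubstituted enoate resists conjugate addition and the mild base should leave the silyl ether and C5 intact.

Step 6
Reactants: 7 (2E,5S,6E)-5-(tert-butyldimethylsilyloxy)-3,7-dimethylnona-2,6-dien-8-ynoic acid
Product: 10 (4S)-4-(tert-butyldimethylsilyloxy)-7-ethynyl-7-methyl-2-methylidenebicyclo[3.1.1]heptan-6-one, via acid chloride 8 (not isolated), via vinylketene 9 (not isolated)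
Conditions: 1-chloro-N,N,2-trimethylprop-1-en-1-amine, CH2Cl2, 0 °C; then Et3N, PhMe, 110 °C, high dilution
Reagents that add atoms: none
Why: Intramolecular vinylketene–alkene [2+2] cycloaddition: Et3N removes a proton from the methyl group cis to COCl, and the ketene carbonyl carbon bonds to C6 of the chain (charge at the tertiary propargylic C7), which should give the bridged bicyclo[3.1.1] mode; the suprafacial addition to the E-alkene places the 7-methyl syn and the ethynyl group anti to the three-carbon bridge, and A(1,3) strain (C5–H eclipsing the alkene) makes the ketene add anti to the silyloxy group, so the 5S centre fixes the absolute configuration of both bridgeheads and C7 (minor diastereomer removable by chromatography).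

Step 7
Reactants: 10 (4S)-4-(tert-butyldimethylsilyloxy)-7-ethynyl-7-methyl-2-methylidenebicyclo[3.1.1]heptan-6-one
Product: 11 (4S)-7-acetyl-4-(tert-butyldimethylsilyloxy)-7-methyl-2-methylidenebicyclo[3.1.1]heptan-6-one
Conditions: (IPr)AuCl (2 mol%), AgSbF6 (2 mol%), 1,4-dioxane/H2O, 80 °C
Reagents that add atoms: water, O
Why: Gold(I)-catalysed Markovnikov hydration of the terminal alkyne should give the methyl ketone under neutral conditions that spare the strained ketone, the 1,1-disubstituted alkene and the silyl ether.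

Step 8
Reactants: 11 (4S)-7-acetyl-4-(tert-butyldimethylsilyloxy)-7-methyl-2-methylidenebicyclo[3.1.1]heptan-6-one
Product: 12 1-[(4S)-4-(tert-butyldimethylsilyloxy)-7-methyl-2-methylidene-6,6-bis(phenylselanyl)bicyclo[3.1.1]heptan-7-yl]ethanone
Conditions: PhSeH (2.2 equiv), ZnCl2 (0.5 equiv), CH2Cl2, 0 °C → rt, dark
Reagents that add atoms: benzeneselenol, [SeH]c1ccccc1
Why: Selenoketalisation should take place at the cyclobutanone, whose change from sp2 to sp3 releases angle strain, in preference to the hindered neopentyl-type methyl ketone.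

Step 9
Reactants: 12 1-[(4S)-4-(tert-butyldimethylsilyloxy)-7-methyl-2-methylidene-6,6-bis(phenylselanyl)bicyclo[3.1.1]heptan-7-yl]ethanone; 13 2-methyl-1-(trimethylsilyloxy)prop-1-ene
Product: 16 (1S)-1-(tert-butyldimethylsilyloxy)-5-(phenylselanyl)longipina-3(12),7-dien-9-one, via keto-aldehyde 14 (not isolated), via aldol 15 (not isolated)
Conditions: SnCl4, CH2Cl2, −78 °C; then NaOMe, MeOH, −78 → 45 °C (one pot)
Reagents that add atoms: none
Why: SnCl4 ionises one C–Se bond to a selenium-stabilised carbenium ion at bridge carbon C5, which cannot eliminate because both neighbours are bridgeheads, and the silyl enol ether attacks it through its fully substituted carbon (Mukaiyama-type alkylation by an α-seleno cation, the analogue of thionium alkylation) to form C5–C6 and the non-enolisable aldehyde 14. On addition of NaOMe the acetyl group, enolisable only at its methyl carbon C8, adds to the aldehyde and aldol 15 dehydrates (intramolecular Claisen–Schmidt condensation), which forms C7–C8. The seven-membered ring closes in a 7-(enolendo)-exo-trig aldol mode. C5 is the only new stereocentre: the nucleophile should enter anti to the C1–C2–C3 bridge and to the C1 silyloxy group that shields the other face, which is also the only orientation from which the chain can reach the acetyl group, so a wrong C5 epimer stays open and is removed; C7 remains sp2 and is set in step 10. The step needs chemoselective ionisation of the selenoketal beside the hindered ketone and the silyl ether (low temperature, one equivalent of Lewis acid) and C-attack of the enol ether, both usual for soft α-hetero cations.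

Step 10
Reactants: 16 (1S)-1-(tert-butyldimethylsilyloxy)-5-(phenylselanyl)longipina-3(12),7-dien-9-one
Product: 18 (1S,7R)-1-(tert-butyldimethylsilyloxy)-7-hydroxy-5-(phenylselanyl)longipin-3(12)-en-9-one, via boronate 17 (not isolated)
Conditions: CuCl (10 mol%), NaOt-Bu, Josiphos-type bisphosphine, B2pin2, MeOH, THF, rt; then NaBO3·4H2O, THF/H2O, 0 °C; aq. Na2SO3
Reagents that add atoms: sodium perborate, [Na+].[O-]OB=O
Why: Copper-catalysed asymmetric conjugate borylation of the cyclic enone followed by stereoretentive C–B oxidation; the two faces of C7=C8 differ only through remote groups, so the chiral ligand on copper should control C7 (7R), and the selenide has no β-hydrogen that can be eliminated (any selenoxide is returned by the sulfite work-up).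

Step 11
Reactants: 18 (1S,7R)-1-(tert-butyldimethylsilyloxy)-7-hydroxy-5-(phenylselanyl)longipin-3(12)-en-9-one
Product: 19 (1S,7R)-1-(tert-butyldimethylsilyloxy)-7-hydroxylongipin-3(12)-en-9-one
Conditions: Bu3SnH, AIBN, PhH, 80 °C
Reagents that add atoms: none
Why: Radical deselenation: homolysis of the tertiary C–Se bond and hydrogen transfer to the cyclobutyl radical should give C5–H, whose configuration is fixed by the ring; the step is placed after the enone is consumed so that the C5 radical has no β-vinyl group that could migrate.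

Step 12
Reactants: 19 (1S,7R)-1-(tert-butyldimethylsilyloxy)-7-hydroxylongipin-3(12)-en-9-one; 20 3-methylbut-2-enal
Product: 21 (1S,7R,9R)-1-(tert-butyldimethylsilyloxy)-9-hydroxylongipin-3(12)-en-7-yl 3-methylbut-2-enoate
Conditions: SmI2 (0.3 equiv), THF, −10 °C, dark
Reagents that add atoms: none
Why: Evans–Tishchenko reduction: the C7 hydroxyl forms a samarium-bound hemiacetal with the enal and delivers its hydride through a six-membered chair to C9=O, which should set C9 (9R) anti to C7 and leave the senecioate on O7.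

Step 13
Reactants: 21 (1S,7R,9R)-1-(tert-butyldimethylsilyloxy)-9-hydroxylongipin-3(12)-en-7-yl 3-methylbut-2-enoate; 22 (E)-2-methylbut-2-enoyl chloride
Product: 23 (1S,7R,9R)-1-(tert-butyldimethylsilyloxy)-7-(3-methylbut-2-enoyloxy)longipin-3(12)-en-9-yl (E)-2-methylbut-2-enoate
Conditions: pyridine, DMAP (cat.), CH2Cl2, 0 → 40 °C
Reagents that add atoms: none
Why: DMAP-catalysed acylation of the hindered secondary alcohol; the E-configured tigloyl group should not isomerise and no stereocentre is touched.

Step 14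
Reactants: 23 (1S,7R,9R)-1-(tert-butyldimethylsilyloxy)-7-(3-methylbut-2-enoyloxy)longipin-3(12)-en-9-yl (E)-2-methylbut-2-enoate
Product: 24 (1S,7R,9R)-1-hydroxy-7-(3-methylbut-2-enoyloxy)longipin-3(12)-en-9-yl (E)-2-methylbut-2-enoate
Conditions: HF·pyridine, THF/pyridine, 0 °C → rt
Reagents that add atoms: none
Why: Buffered fluoride desilylation should free the C1 alcohol without ester cleavage or migration.

Step 15
Reactants: 24 (1S,7R,9R)-1-hydroxy-7-(3-methylbut-2-enoyloxy)longipin-3(12)-en-9-yl (E)-2-methylbut-2-enoate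
Product: 26 (7R,9R)-7-(3-methylbut-2-enoyloxy)-1-oxolongipin-2-en-9-yl (E)-2-methylbut-2-enoate, via exocyclic enone 25 (not isolated)
Conditions: Dess–Martin periodinane, NaHCO3, CH2Cl2, rt; then DBU (cat.)
Reagents that add atoms: none
Why: Dess–Martin oxidation gives the β,γ-unsaturated ketone and base-catalysed isomerisation should move the exocyclic double bond into conjugation (only C2 is enolisable, C11 being a bridgehead), which completes the 3-methyl-2-en-1-one.

Compound list
1 | (E)-3-methylpent-2-en-4-yn-1-ol | C#C/C(C)=C/CO | starting material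
2 | (E)-3-methylpent-2-en-4-ynal | C#C/C(C)=C/C=O | intermediate
3 | methyl 3-methylbut-2-enoate | COC(=O)C=C(C)C | starting material
4 | tert-butyl[(1-methoxy-3-methylbuta-1,3-dien-1-yl)oxy]dimethylsilane (enol ether geometry not defined) | C=C(C)C=C(OC)O[Si](C)(C)C(C)(C)C | intermediate
5 | methyl (2E,5S,6E)-5-hydroxy-3,7-dimethylnona-2,6-dien-8-ynoate | COC(=O)/C=C(\C)C[C@H](O)/C=C(\C)C#C | intermediate
6 | methyl (2E,5S,6E)-5-(tert-butyldimethylsilyloxy)-3,7-dimethylnona-2,6-dien-8-ynoate | COC(=O)/C=C(\C)C[C@H](O[Si](C)(C)C(C)(C)C)/C=C(\C)C#C | intermediate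
7 | (2E,5S,6E)-5-(tert-butyldimethylsilyloxy)-3,7-dimethylnona-2,6-dien-8-ynoic acid | OC(=O)/C=C(\C)C[C@H](O[Si](C)(C)C(C)(C)C)/C=C(\C)C#C | intermediate
8 | acid chloride of 7 | ClC(=O)/C=C(\C)C[C@H](O[Si](C)(C)C(C)(C)C)/C=C(\C)C#C | intermediate
9 | vinylketene, (5S,6E)-5-(tert-butyldimethylsilyloxy)-7-methyl-3-methylidenenona-1,6-dien-8-yn-1-one | O=C=CC(=C)C[C@H](O[Si](C)(C)C(C)(C)C)/C=C(\C)C#C | intermediate
10 | (4S)-4-(tert-butyldimethylsilyloxy)-7-ethynyl-7-methyl-2-methylidenebicyclo[3.1.1]heptan-6-one; 7-methyl syn and ethynyl anti to the C2–C4 bridge, silyloxy group on the side of the C6 carbonyl bridge | O=C1[C@@H]2C(=C)C[C@H](O[Si](C)(C)C(C)(C)C)[C@H]1[C@]2(C)C#C | intermediate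
11 | (4S)-7-acetyl-4-(tert-butyldimethylsilyloxy)-7-methyl-2-methylidenebicyclo[3.1.1]heptan-6-one; acetyl anti to the C2–C4 bridge | O=C1[C@@H]2C(=C)C[C@H](O[Si](C)(C)C(C)(C)C)[C@H]1[C@]2(C)C(C)=O | intermediate
12 | 6,6-bis(phenylselanyl) ketal of 11 at the ring ketone | c1ccccc1[Se]C2([Se]c1ccccc1)[C@@H]3C(=C)C[C@H](O[Si](C)(C)C(C)(C)C)[C@H]2[C@]3(C)C(C)=O | intermediate
13 | 2-methyl-1-(trimethylsilyloxy)prop-1-ene | CC(C)=CO[Si](C)(C)C | starting material
14 | keto-aldehyde: 2-methyl-2-[7-acetyl-4-silyloxy-7-methyl-2-methylidene-6-(phenylselanyl)bicyclo[3.1.1]heptan-6-yl]propanal; aldehyde chain anti and selenium syn to the C2–C4 bridge | O=CC(C)(C)[C@@]1([Se]c2ccccc2)[C@@H]3C(=C)C[C@H](O[Si](C)(C)C(C)(C)C)[C@H]1[C@]3(C)C(C)=O | intermediate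
15 | aldol: (1S)-1-(tert-butyldimethylsilyloxy)-7-hydroxy-5-(phenylselanyl)longipin-3(12)-en-9-one, both C7 epimers | O=C1CC(O)C(C)(C)[C@]2([Se]c3ccccc3)[C@H]4[C@@H](O[Si](C)(C)C(C)(C)C)CC(=C)[C@@H]2[C@]41C | intermediate
16 | (1S)-1-(tert-butyldimethylsilyloxy)-5-(phenylselanyl)longipina-3(12),7-dien-9-one; selenium on C5 syn to the C1–C3 bridge | O=C1C=CC(C)(C)[C@]2([Se]c3ccccc3)[C@H]4[C@@H](O[Si](C)(C)C(C)(C)C)CC(=C)[C@@H]2[C@]41C | intermediate
17 | C7 pinacol boronate of the saturated ketone (boron where the 7-OH of 18 stands) | O=C1C[C@@H](B3OC(C)(C)C(C)(C)O3)C(C)(C)[C@]2([Se]c3ccccc3)[C@H]4[C@@H](O[Si](C)(C)C(C)(C)C)CC(=C)[C@@H]2[C@]41C | intermediate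
18 | (1S,7R)-1-(tert-butyldimethylsilyloxy)-7-hydroxy-5-(phenylselanyl)longipin-3(12)-en-9-one | O=C1C[C@@H](O)C(C)(C)[C@]2([Se]c3ccccc3)[C@H]4[C@@H](O[Si](C)(C)C(C)(C)C)CC(=C)[C@@H]2[C@]41C | intermediate
19 | (1S,7R)-1-(tert-butyldimethylsilyloxy)-7-hydroxylongipin-3(12)-en-9-one | O=C1C[C@@H](O)C(C)(C)[C@@H]2[C@H]3[C@@H](O[Si](C)(C)C(C)(C)C)CC(=C)[C@@H]2[C@]31C | intermediate
20 | 3-methylbut-2-enal | CC(C)=CC=O | starting material
21 | (1S,7R,9R)-1-(tert-butyldimethylsilyloxy)-9-hydroxylongipin-3(12)-en-7-yl 3-methylbut-2-enoate | O[C@@H]1C[C@@H](OC(=O)C=C(C)C)C(C)(C)[C@@H]2[C@H]3[C@@H](O[Si](C)(C)C(C)(C)C)CC(=C)[C@@H]2[C@]31C | intermediate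
22 | (E)-2-methylbut-2-enoyl chloride | C/C=C(\C)C(Cl)=O | starting material
23 | (1S,7R,9R)-1-(tert-butyldimethylsilyloxy)-7-(3-methylbut-2-enoyloxy)longipin-3(12)-en-9-yl (E)-2-methylbut-2-enoate | C/C=C(\C)C(=O)O[C@@H]1C[C@@H](OC(=O)C=C(C)C)C(C)(C)[C@@H]2[C@H]3[C@@H](O[Si](C)(C)C(C)(C)C)CC(=C)[C@@H]2[C@]31C | intermediate
24 | (1S,7R,9R)-1-hydroxy-7-(3-methylbut-2-enoyloxy)longipin-3(12)-en-9-yl (E)-2-methylbut-2-enoate | C/C=C(\C)C(=O)O[C@@H]1C[C@@H](OC(=O)C=C(C)C)C(C)(C)[C@@H]2[C@H]3[C@@H](O)CC(=C)[C@@H]2[C@]31C | intermediate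
25 | (7R,9R)-7-(3-methylbut-2-enoyloxy)-1-oxolongipin-3(12)-en-9-yl (E)-2-methylbut-2-enoate | C/C=C(\C)C(=O)O[C@@H]1C[C@@H](OC(=O)C=C(C)C)C(C)(C)[C@@H]2[C@H]3C(=O)CC(=C)[C@@H]2[C@]31C | intermediate
26 | (7R,9R)-7-(3-methylbut-2-enoyloxy)-1-oxolongipin-2-en-9-yl (E)-2-methylbut-2-enoate (CNP0277258.1) | C/C=C(\C)C(=O)O[C@@H]1C[C@@H](OC(=O)C=C(C)C)C(C)(C)[C@@H]2[C@H]3C(=O)C=C(C)[C@@H]2[C@]31C | target

Total step count: 15. Longest linear sequence: 14 (steps 1 and 3–15; step 2 is the one-step side branch).

Steps most likely to fail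

Step 9 (key step). Capture of the α-seleno cation by the hindered enol ether may lose out to return of selenolate or to attack by the enol of the neighbouring ketone, and selenolate may later add reversibly to the new enone. The fallback ties the two-carbon unit to C8 first. It sets out from 12: condensation with isobutyraldehyde (LDA, THF, −78 °C; then MsCl, Et3N, DBU) should give the (E)-enone F1, and TMSOTf/Et3N converts it into the trimethylsilyl dienol ether F2. SnCl4 (CH2Cl2, −78 °C) then ionises the selenoketal, and the γ-carbon of the dienol ether closes the seven-membered ring from the only face it can reach (intramolecular vinylogous Mukaiyama reaction). This comes back to the route at 16.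

Step 6. The alkene of the enyne may be too electron-poor for the ketene, so that ketene oligomerisation outruns the cycloaddition. The fallback sets out from 6: semi-hydrogenation (H2, Lindlar catalyst, quinoline) gives the triene ester F3 and saponification the triene acid F4. The protocol of step 6 (acid chloride F5 and vinylketene F6, neither isolated) then lets the more nucleophilic diene terminus react and should give the 7-vinyl ketone F7. Wacker oxidation (PdCl2, CuCl, O2, DMF/H2O) of the vinyl group comes back to the route at 11.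

Step 10. Conjugate borylation at the neopentyl β-carbon C7 may stall or proceed with poor catalyst control. The fallback makes the C7–O bond by aldol addition instead of conjugate addition. It sets out from 12 and 13: SnCl4 at −78 °C with aqueous work-up isolates 14, and LiHMDS (THF, −78 °C) closes the ring to aldol 15 as both C7 epimers. Chromatography separates 18 from the 7-epi ketol F8, which is returned to the epimer mixture by retro-aldol/aldol equilibration (catalytic KOt-Bu, THF, 0 °C). This comes back to the route at 18.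

Further compounds
F1 | step 9 | (E)-enone from 12 and isobutyraldehyde, 1-[bicyclic selenoketal-7-yl]-4-methylpent-2-en-1-one | c1ccccc1[Se]C2([Se]c1ccccc1)[C@@H]3C(=C)C[C@H](O[Si](C)(C)C(C)(C)C)[C@H]2[C@]3(C)C(=O)/C=C/C(C)C
F2 | step 9 | trimethylsilyl dienol ether of F1 | c1ccccc1[Se]C2([Se]c1ccccc1)[C@@H]3C(=C)C[C@H](O[Si](C)(C)C(C)(C)C)[C@H]2[C@]3(C)C(O[Si](C)(C)C)=CC=C(C)C
F3 | step 6 | methyl (2E,5S,6E)-5-(tert-butyldimethylsilyloxy)-3,7-dimethylnona-2,6,8-trienoate | COC(=O)/C=C(\C)C[C@H](O[Si](C)(C)C(C)(C)C)/C=C(\C)C=C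
F4 | step 6 | (2E,5S,6E)-5-(tert-butyldimethylsilyloxy)-3,7-dimethylnona-2,6,8-trienoic acid | OC(=O)/C=C(\C)C[C@H](O[Si](C)(C)C(C)(C)C)/C=C(\C)C=C
F5 | step 6 | acid chloride of F4 | ClC(=O)/C=C(\C)C[C@H](O[Si](C)(C)C(C)(C)C)/C=C(\C)C=C
F6 | step 6 | vinylketene from F5 | O=C=CC(=C)C[C@H](O[Si](C)(C)C(C)(C)C)/C=C(\C)C=C
F7 | step 6 | (4S)-4-(tert-butyldimethylsilyloxy)-7-ethenyl-7-methyl-2-methylidenebicyclo[3.1.1]heptan-6-one | O=C1[C@@H]2C(=C)C[C@H](O[Si](C)(C)C(C)(C)C)[C@H]1[C@]2(C)C=C
F8 | step 10 | (1S,7S)-1-(tert-butyldimethylsilyloxy)-7-hydroxy-5-(phenylselanyl)longipin-3(12)-en-9-one | O=C1C[C@H](O)C(C)(C)[C@]2([Se]c3ccccc3)[C@H]4[C@@H](O[Si](C)(C)C(C)(C)C)CC(=C)[C@@H]2[C@]41C
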